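**Retrosynthetic overview**
- The C2–aryl bond of ring C is cut first: an 8-prenyl-7-silyloxychromone plus (2,2-dimethylchroman-6-yl)boronic acid, joined by a rhodium-catalysed asymmetric 1,4-addition that sets C2 as (S).
- The prenyl group at C8 comes from O-allylation of 7-hydroxychromone, aromatic Claisen rearrangement to C8 and cross-metathesis with 2-methyl-2-butene.
- The boronic acid comes from 2,2-dimethylchroman by bromination para to the ring oxygen (C6), then lithiation and borylation.
- The chroman is made by a formal [4+2] annulation of 2-fluorostyrene with 2-propanol: the C3–C2 bond by radical addition to the vinyl terminus, the O1–C8a bond by ipso displacement of fluoride. The enabling feature is that on ring B the ether oxygen carbon (C8a) is ortho to the carbon carrying the C4–C3 chain (C4a), so the radical-accepting CH2 and the C–F carbon sit four atoms apart and match the C–O unit of 2-propanol; C6, para to that oxygen, is the only other substituted ring position, so the new oxygen then directs bromination there.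
- Ring order: the dihydropyran ring of the chroman is the only ring built (step 1); rings A and C arrive intact in 7-hydroxychromone, and ring C is brought to the chroman-4-one level in step 8.

Key step: step 1

Remark: the sense of induction in step 8 is assigned by analogy with (S)-biaryl-bisphosphine complexes of monovalent rhodium on cyclic enones and coumarins; if the first run shows the opposite sense, the (R)-ligand is used.

Step 1
Reactants: 1 2-fluorostyrene; 2 2-propanol
Product: 4 2,2-dimethylchroman, via 4-(2-fluorophenyl)-2-methylbutan-2-ol 3 (not isolated)
Conditions: (nBu4N)4[W10O32] (2 mol %), 2-propanol–MeCN (1:1), 390 nm LEDs, 25 °C, degassed, dilute in 1; then evaporate, KOtBu (2.5 equiv), DMSO, 90 °C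
Reagents that add atoms: none
Why: Proposed new method: photoexcited decatungstate abstracts the hydridic α-C–H of 2-propanol, the nucleophilic 2-hydroxy-2-propyl radical adds to the terminal vinyl carbon of 1 to give the benzylic radical, and back hydrogen-atom transfer from the reduced polyoxometalate gives alcohol 3 and closes the catalytic cycle. After removal of 2-propanol, the potassium alkoxide of 3 in DMSO displaces fluoride at the ipso carbon, closing the dihydropyran ring in a 6-exo-trig ipso attack (addition–elimination or concerted displacement). The closest known reaction types are the radical (Kharasch–Urry) addition of 2-propanol to styrene, decatungstate-photocatalysed C–H hydroalkylation of alkenes, the photoredox hydroaminoalkylation/SNAr annulation of halogenated vinyl(het)arenes with amines (the aza analogue of this sequence), and intramolecular alkoxide SNAr on aryl fluorides. No stereocentre is formed. The step needs anti-Markovnikov regioselectivity, secured by formation of the benzylic radical; suppression of telomerisation, secured by dilution, the large excess of 2-propanol and fast back hydrogen transfer; and closure by the tethered tertiary alkoxide in preference to tert-butoxide, secured by intramolecularity. Only the fluorine-bearing carbon is within reach of the tether, and an elimination–addition pathway through the 2,3-aryne would deliver oxygen to the same carbon, so the constitution of 4 does not depend on which ionic pathway operates.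

Step 2
Reactants: 4 2,2-dimethylchroman
Product: 5 6-bromo-2,2-dimethylchroman
Conditions: NBS, MeCN, 0 °C to 25 °C, dark
Reagents that add atoms: N-bromosuccinimide, O=C1CCC(=O)N1Br
Why: electrophilic aromatic bromination of an alkyl aryl ether with NBS in MeCN goes para to the ring oxygen, and in 4 that position is C6, the carbon that must later bond to C2 of the flavanone.

Step 3
Reactants: 5 6-bromo-2,2-dimethylchroman
Product: 6 (2,2-dimethylchroman-6-yl)boronic acid
Conditions: n-BuLi, THF, −78 °C; B(OiPr)3, −78 °C to 25 °C; aq. HCl
Reagents that add atoms: triisopropyl borate, CC(C)OB(OC(C)C)OC(C)C; water, O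
Why: bromine–lithium exchange followed by borate trapping and acidic hydrolysis is the standard route to an electron-rich arylboronic acid, and 5 has no acidic or electrophilic site to interfere.

Step 4
Reactants: 7 7-hydroxychromone (7-hydroxy-4H-chromen-4-one)
Product: 8 7-(allyloxy)chromone
Conditions: allyl bromide, K2CO3, acetone, reflux
Reagents that add atoms: allyl bromide, C=CCBr
Why: Williamson ether synthesis on the acidic 7-hydroxyl (a vinylogous carboxylic acid) with a mild carbonate base that leaves the pyranone untouched.

Step 5
Reactants: 8 7-(allyloxy)chromone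
Product: 9 8-allyl-7-hydroxychromone
Conditions: N,N-diethylaniline, 200 °C
Reagents that add atoms: none
Why: aromatic Claisen rearrangement ([3,3]-sigmatropic shift, then tautomerisation), which should go to C8 and not C6 because the C7–C8 bond of the benzopyranone has the higher double-bond character, as in the rearrangement of 2-naphthyl allyl ether to C1.

Step 6
Reactants: 9 8-allyl-7-hydroxychromone
Product: 10 8-allyl-7-(triisopropylsilyloxy)chromone
Conditions: TIPSCl, imidazole, DMF, 25 °C
Reagents that add atoms: chlorotriisopropylsilane, CC(C)[Si](Cl)(C(C)C)C(C)C
Why: silylation of the phenol masks the acidic hydroxyl that would otherwise protonate the aryl–rhodium species in step 8, using a group that fluoride later removes without acid or strong base.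

Step 7
Reactants: 10 8-allyl-7-(triisopropylsilyloxy)chromone
Product: 11 8-(3-methylbut-2-enyl)-7-(triisopropylsilyloxy)chromone
Conditions: 2-methyl-2-butene (excess), second-generation Grubbs catalyst RuCl2(=CHPh)(PCy3)(H2IMes) (5 mol %), CH2Cl2, 40 °C, sealed tube
Reagents that add atoms: 2-methyl-2-butene, CC=C(C)C
Why: olefin cross-metathesis of a terminal allylarene with excess 2-methyl-2-butene converts allyl into prenyl with loss of propene, the trisubstituted product being the unreactive end point, while the electron-poor endocyclic C2=C3 bond of the chromone does not take part.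

Step 8
Reactants: 11 8-(3-methylbut-2-enyl)-7-(triisopropylsilyloxy)chromone; 6 (2,2-dimethylchroman-6-yl)boronic acid
Product: 12 (2S)-2-(2,2-dimethylchroman-6-yl)-8-(3-methylbut-2-enyl)-7-(triisopropylsilyloxy)chroman-4-one
Conditions: [Rh(OH)(cod)]2 (1.5 mol %), (S)-MeO-F12-BIPHEP [(S)-2,2'-bis[bis(3,4,5-trifluorophenyl)phosphino]-6,6'-dimethoxy-1,1'-biphenyl] (3.3 mol %), 6 (2.5 equiv), toluene–H2O (10:1), 50 °C
Reagents that add atoms: none
Why: rhodium-catalysed asymmetric 1,4-addition of an arylboronic acid to a chromone (Hayashi–Miyaura type), in which the aryl–rhodium species carrying the electron-poor (S)-biaryl bisphosphine inserts the C2=C3 bond on one enantioface and so sets C2 as (S) under ligand control, and hydrolysis of the rhodium enolate gives the chroman-4-one under near-neutral conditions that do not open ring C; the isolated trisubstituted prenyl alkene is inert.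

Step 9
Reactants: 12 (2S)-2-(2,2-dimethylchroman-6-yl)-8-(3-methylbut-2-enyl)-7-(triisopropylsilyloxy)chroman-4-one
Product: 13 euchrenone a17, (2S)-2-(2,2-dimethylchroman-6-yl)-7-hydroxy-8-(3-methylbut-2-enyl)chroman-4-one
Conditions: TBAF, AcOH, THF, 0 °C
Reagents that add atoms: none
Why: fluoride-mediated desilylation of an aryl silyl ether, buffered with acetic acid so that the phenoxide is protonated at once and neither retro-oxa-Michael racemisation at C2 nor acid-induced cyclisation of the prenyl group onto the 7-hydroxyl should occur.

**Compound list**
1 | 2-fluorostyrene | C=Cc1ccccc1F | starting material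
2 | 2-propanol | CC(C)O | starting material
3 | 4-(2-fluorophenyl)-2-methylbutan-2-ol | CC(C)(O)CCc1ccccc1F | intermediate
4 | 2,2-dimethylchroman | CC1(C)CCc2ccccc2O1 | intermediate
5 | 6-bromo-2,2-dimethylchroman | CC1(C)CCc2cc(Br)ccc2O1 | intermediate
6 | (2,2-dimethylchroman-6-yl)boronic acid | CC1(C)CCc2cc(B(O)O)ccc2O1 | intermediate
7 | 7-hydroxychromone | O=c1ccoc2cc(O)ccc12 | starting material
8 | 7-(allyloxy)chromone | C=CCOc1ccc2c(c1)occc2=O | intermediate
9 | 8-allyl-7-hydroxychromone | C=CCc1c(O)ccc2c1occc2=O | intermediate
10 | 8-allyl-7-(triisopropylsilyloxy)chromone | C=CCc1c(O[Si](C(C)C)(C(C)C)C(C)C)ccc2c1occc2=O | intermediate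
11 | 8-(3-methylbut-2-enyl)-7-(triisopropylsilyloxy)chromone | CC(C)=CCc1c(O[Si](C(C)C)(C(C)C)C(C)C)ccc2c1occc2=O | intermediate
12 | (2S)-2-(2,2-dimethylchroman-6-yl)-8-(3-methylbut-2-enyl)-7-(triisopropylsilyloxy)chroman-4-one | CC(C)=CCc1c(O[Si](C(C)C)(C(C)C)C(C)C)ccc2c1O[C@H](c1ccc3c(c1)CCC(C)(C)O3)CC2=O | intermediate
13 | euchrenone a17, (2S)-2-(2,2-dimethylchroman-6-yl)-7-hydroxy-8-(3-methylbut-2-enyl)chroman-4-one | CC(C)=CCc1c(O)ccc2c1O[C@H](c1ccc3c(c1)CCC(C)(C)O3)CC2=O | target

**Step count**
Total: 9 steps. Longest linear sequence: 6 steps (steps 4 to 9, from 7-hydroxychromone); the boronic acid branch is 3 steps (steps 1 to 3) and joins at step 8.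

**Steps most likely to fail**

Step 1 (Proposed new method). Two processes may go wrong: telomerisation of the styrene may outrun hydrogen return to the benzylic radical, and ipso substitution of the unactivated fluoride may be too slow. The fallback sets out from 1 and comes back at 4, using polar carbon–carbon bond formation and an elimination–addition ring closure. Radical anti-Markovnikov hydrobromination of 1 (HBr, AIBN, hexane, 0 °C) should give 1-(2-bromoethyl)-2-fluorobenzene F1. Magnesium in THF converts it into 2-(2-fluorophenyl)ethylmagnesium bromide F2, which adds to acetone to give 3, now isolated. Treatment of 3 with s-BuLi (2.2 equiv) in THF from −78 °C to 25 °C forms the alkoxide, lithiates the position next to fluorine and expels LiF to give the aryne alkoxide lithium 4-(2,3-didehydrophenyl)-2-methylbutan-2-olate F3. The tethered alkoxide traps the aryne at the near carbon, and protonation gives 4.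

Step 8. Insertion of the electron-rich chromone may be slow, so that protodeboronation of the electron-rich boronic acid consumes the aryl donor, or the facial selectivity may be insufficient. The fallback sets out from 5 and 11 and comes back at 13 by the chalcone route with resolution. Bromine–lithium exchange on 5 and quenching with DMF should give 2,2-dimethylchroman-6-carbaldehyde F4. Aqueous KOH in ethanol at reflux opens the pyranone of 11 with loss of formate and of the silyl group to give 1-[2,4-dihydroxy-3-(3-methylbut-2-enyl)phenyl]ethanone F5. Claisen–Schmidt condensation of F5 with F4 (aq. KOH, EtOH, 25 °C) gives (E)-1-[2,4-dihydroxy-3-(3-methylbut-2-enyl)phenyl]-3-(2,2-dimethylchroman-6-yl)prop-2-en-1-one F6. Oxa-Michael cyclisation (NaOAc, EtOH, reflux) gives the racemic flavanone F7, and preparative HPLC on a chiral stationary phase delivers 13; the unwanted antipode can be racemised with mild base and recycled.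

Step 5. Regiocontrol between C8 and C6 may be incomplete, and the ortho-allylphenol may cyclise or decompose at 200 °C. The fallback sets out from 7 and comes back at 11, installing the prenyl group by cross-coupling. Iodination of 7 with N-iodosuccinimide in DMF should give 7-hydroxy-8-iodochromone F8. Silylation (TIPSCl, imidazole, DMF) gives 8-iodo-7-(triisopropylsilyloxy)chromone F9. Stille coupling with tributyl(3-methylbut-2-enyl)stannane (Pd(PPh3)4, a zerovalent palladium complex, DMF, 90 °C) gives 11 directly, which also makes steps 4 to 7 unnecessary.

**Further compounds**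
F1 | step 1 | 1-(2-bromoethyl)-2-fluorobenzene | BrCCc1ccccc1F
F2 | step 1 | 2-(2-fluorophenyl)ethylmagnesium bromide | Fc1ccccc1CC[Mg]Br
F3 | step 1 | lithium 4-(2,3-didehydrophenyl)-2-methylbutan-2-olate | [Li+].CC(C)([O-])CCC1=CC=CC#C1
F4 | step 8 | 2,2-dimethylchroman-6-carbaldehyde | CC1(C)CCc2cc(C=O)ccc2O1
F5 | step 8 | 1-[2,4-dihydroxy-3-(3-methylbut-2-enyl)phenyl]ethanone | CC(=O)c1ccc(O)c(CC=C(C)C)c1O
F6 | step 8 | (E)-1-[2,4-dihydroxy-3-(3-methylbut-2-enyl)phenyl]-3-(2,2-dimethylchroman-6-yl)prop-2-en-1-one | CC(C)=CCc1c(O)ccc(C(=O)/C=C/c2ccc3OC(C)(C)CCc3c2)c1O
F7 | step 8 | racemic 2-(2,2-dimethylchroman-6-yl)-7-hydroxy-8-(3-methylbut-2-enyl)chroman-4-one | CC(C)=CCc1c(O)ccc2c1OC(c1ccc3c(c1)CCC(C)(C)O3)CC2=O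
F8 | step 5 | 7-hydroxy-8-iodochromone | O=c1ccoc2c(I)c(O)ccc12
F9 | step 5 | 8-iodo-7-(triisopropylsilyloxy)chromone | CC(C)[Si](Oc1ccc2c(c1I)occc2=O)(C(C)C)C(C)C
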